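**Assumption:** the acyl group is tiglate (E), as the SMILES specifies. E/Z mixtures of enoate 10 are carried forward because the allylchromium intermediate equilibrates.

## Retrosynthetic overview
1. Lychnophorolide B comes from tiglation at C8 and desilylation at C15 of a macrocycle. The macrocycle is formed by an intramolecular Cr(II) allylation (C6–C7) of a Z-enal with a 2-(bromomethyl)enoate. This step closes the 10-membered carbocycle, and lactonisation then gives the trans-α-methylene-γ-lactone.
2. The Z-enal and the 3(2H)-furanone with its quaternary C10 ether are made together, by a dearomative oxidative spiro-cyclisation and ring-opening of a 2-(acylmethyl)-3-(silyloxymethyl)furan. This is the key step.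
3. The furan is 2-methylfuran-3-carboxylic acid, coupled through its lateral carbanion to a chiral α-hydroxy-γ-lactone. That lactone comes from (S)-benzyl glycidyl ether and propionate, with C8 from the epoxide and C10 from anti-selective enolate hydroxylation.
4. Rings are formed in this order: a γ-lactone template that is later opened, the furan (feedstock), the furanone (by dearomatisation), and finally the 10-membered ring with the target lactone.

## Route

**Step 1**
Reactants: 1 (S)-benzyl glycidyl ether; 2 propionic acid
Product: 3 (5S)-5-(benzyloxymethyl)-3-methyloxolan-2-one, as a C3 epimer mixture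
Conditions: 2, LDA (2.2 equiv), THF, 0 °C; then 1, −20 → 25 °C; then cat. TsOH, PhMe, 60 °C
Reagents that add atoms: none
Why: The propionate dianion opens the epoxide at the terminal carbon, and acid closes the γ-lactone; this is epoxide opening by a carboxylic acid dianion. C8 keeps the epoxide configuration (S), and the C3 epimers converge in Step 2.

**Step 2**
Reactants: 3
Product: 4 (3R,5S)-5-(benzyloxymethyl)-3-hydroxy-3-methyloxolan-2-one
Conditions: LiHMDS, THF, −78 °C; then Davis oxaziridine, −78 °C
Reagents that add atoms: 2-(phenylsulfonyl)-3-phenyloxaziridine, O=S(=O)(c1ccccc1)N1OC1c1ccccc1 (supplies the OH oxygen)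
Why: Enolate hydroxylation occurs anti to the C5 substituent, which puts OH trans and Me cis to C7 and sets C10 as R (Rubottom/Davis-type α-hydroxylation).

**Step 3**
Reactants: 4
Product: 5 (3R,5S)-3-hydroxy-5-(hydroxymethyl)-3-methyloxolan-2-one
Conditions: H2 (1 atm), 10% Pd/C, EtOAc, 25 °C
Reagents that add atoms: none
Why: The benzyl ether is cleaved by hydrogenolysis while no other reducible group is present; no stereocentre is touched.

**Step 4**
Reactants: 5
Product: 6 (2S,4R)-4-hydroxy-4-methyl-5-oxooxolane-2-carbaldehyde
Conditions: Dess–Martin periodinane, NaHCO3, CH2Cl2, 0 → 25 °C; used crude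
Reagents that add atoms: none
Why: Mild oxidation of the primary alcohol gives the aldehyde without epimerising C8 (buffered conditions).

**Step 5**
Reactants: 7 triethyl phosphonoacetate
Product: 8 ethyl 2-(diethoxyphosphoryl)-3-hydroxypropanoate
Conditions: (CH2O)n, cat. K2CO3, THF/H2O, 0 → 25 °C
Reagents that add atoms: paraformaldehyde, C=O
Why: Base-catalysed hydroxymethylation of the active methylene (aldol-type); the mild conditions avoid Horner–Wadsworth–Emmons elimination.

**Step 6**
Reactants: 8
Product: 9 ethyl 3-(tert-butyldimethylsilyloxy)-2-(diethoxyphosphoryl)propanoate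
Conditions: TBSCl, imidazole, DMF, 0 → 25 °C
Reagents that add atoms: TBSCl, CC(C)(C)[Si](C)(C)Cl
Why: Standard silylation of the primary alcohol gives the HWE reagent that carries the future C11–CH2O group.

**Step 7**
Reactants: 6; 9
Product: 10 ethyl (E)-2-[(TBSO)methyl]-3-[(2S,4R)-4-hydroxy-4-methyl-5-oxooxolan-2-yl]acrylate
Conditions: LiCl, iPr2NEt, MeCN, 0 → 25 °C
Reagents that add atoms: none
Why: Masamune–Roush Horner–Wadsworth–Emmons olefination under nearly neutral conditions builds the C7=C11 trisubstituted enoate without touching C8, which is the stereocentre next to the aldehyde.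

**Step 8**
Reactants: 10; 11 2-methylfuran-3-carboxylic acid
Product: 12 keto-acid (furan-3-carboxylic acid bearing a CH2C(=O)–C10(OH)Me–C9H2–C8H(OH)–C7=C11 chain)
Conditions: 11 (3.3 equiv), LDA (7.3 equiv), THF, −78 → −20 °C; cool to −78 °C, add 10, warm to −40 °C, then NH4Cl
Reagents that add atoms: none
Why: Proposed new method: the 2-methyl group of the lithium furoate is lithiated laterally, directed by the carboxylate, and the carbanion adds to the lactone carbonyl. The tetrahedral intermediate collapses with ring-opening to the C1 ketone and frees the C8 alkoxide with no new stereocentre. This is modelled on o-toluic acid dianion acylations; the extra equivalents cover the free tertiary OH.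

**Step 9**
Reactants: 12
Product: 13 furan-3-yl-methanol (C15–OH)
Conditions: BH3·SMe2 (1.2 equiv), THF, −10 → 0 °C; MeOH quench
Reagents that add atoms: none
Why: Borane reduces a carboxylic acid faster than a ketone or an ester (hydroboration-type reduction), so C15 reaches the alcohol level.

**Step 10**
Reactants: 13
Product: 14 C15-TBDPS ether
Conditions: TBDPSCl, imidazole, DMF, 0 °C
Reagents that add atoms: TBDPSCl, CC(C)(C)[Si](Cl)(c1ccccc1)c1ccccc1
Why: The hindered silyl chloride protects only the primary alcohol, leaving the C8 secondary and C10 tertiary OH free.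

**Step 11**
Reactants: 14; 15 tiglic acid
Product: 16 C8 tiglate
Conditions: tiglic acid, 2,4,6-Cl3C6H2COCl, Et3N, THF; then 14, DMAP, PhMe, 25 °C
Reagents that add atoms: none
Why: Yamaguchi esterification acylates the secondary C8–OH selectively; the tertiary C10–OH is too hindered, and the (E)-tiglate geometry is kept.

**Step 12**
Reactants: 16
Product: 17 furanone–Z-enal: 3(2H)-furanone with C3–C4(CH2OTBDPS)=C5H–CHO (C3 and C6 cis), C10 quaternary and R
Conditions: NBS (1.05 equiv), NaHCO3, THF/H2O (4:1), 0 °C
Reagents that add atoms: none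
Why: Proposed new method: NBS oxidises the furan to a bromo-oxocarbenium, and the tethered tertiary C10–OH closes 5-exo onto C3 to give a spiro-2,5-dihydrofuran. Ionisation at C6 and hydrolysis open the furan ring to the Z-enal, and loss of H2 from C2 gives the vinylogous ester (furanone). The cis arrangement of C3 and C6 is inherited from the furan ring, the C10 centre is untouched, and the net change is loss of 2 H. The closest known chemistry is the Achmatowicz spiroketalisation of furans combined with acid- or base-promoted cyclodehydration of γ-hydroxy-β-diketones to 3(2H)-furanones. This is the dearomatisation key step.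

**Step 13**
Reactants: 17
Product: 18 allylic alcohol (C11–CH2OH)
Conditions: HF·pyridine, pyridine/THF, 0 °C, 2 h
Reagents that add atoms: none
Why: Buffered HF removes the primary TBS ether and leaves the TBDPS ether, aldehyde, furanone and tiglate intact.

**Step 14**
Reactants: 18
Product: 19 allylic bromide (BrCH2–C11)
Conditions: MsCl, Et3N, CH2Cl2, −20 °C; then LiBr, THF, 0 °C
Reagents that add atoms: LiBr, [Li+].[Br-]
Why: Mesylation followed by Finkelstein-type SN2 displacement converts the allylic alcohol to the bromide under conditions that tolerate the enal.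

**Step 15**
Reactants: 19
Product: 20 macrocycle, C15-TBDPS ether (6R,7R,8S,10R)
Conditions: CrCl2 (10 equiv), DMF, 25 °C, syringe-pump addition (0.003 M); then cat. p-TsOH, CH2Cl2
Reagents that add atoms: none
Why: Intramolecular Nozaki–Hiyama allylation goes through a chair Zimmerman–Traxler transition state via the E-allylchromium. This gives the anti homoallylic alcohol, which lactonises to the trans-fused α-methylene lactone and closes the 10-membered ring. C6 and C7 are set under control of C8 and the macrocycle conformation.

**Step 16**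
Reactants: 20
Product: 21 Lychnophorolide B
Conditions: HF·pyridine, pyridine/THF, 0 → 25 °C, 16 h
Reagents that add atoms: none
Why: Fluoride cleaves the primary silyl ether to release the C15 allylic alcohol; the tiglate, lactone and furanone are stable to buffered HF.

## Compound list
1 | (S)-benzyl glycidyl ether | c1ccccc1COC[C@@H]1CO1 | starting material
2 | propionic acid | CCC(=O)O | starting material
3 | (5S)-5-(benzyloxymethyl)-3-methyloxolan-2-one (C3 epimers) | CC1C[C@@H](COCc2ccccc2)OC1=O | intermediate
4 | (3R,5S)-5-(benzyloxymethyl)-3-hydroxy-3-methyloxolan-2-one | C[C@@]1(O)C[C@@H](COCc2ccccc2)OC1=O | intermediate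
5 | (3R,5S)-3-hydroxy-5-(hydroxymethyl)-3-methyloxolan-2-one | C[C@@]1(O)C[C@@H](CO)OC1=O | intermediate
6 | (2S,4R)-4-hydroxy-4-methyl-5-oxooxolane-2-carbaldehyde | C[C@@]1(O)C[C@@H](C=O)OC1=O | intermediate
7 | triethyl phosphonoacetate | CCOC(=O)CP(=O)(OCC)OCC | starting material
8 | ethyl 2-(diethoxyphosphoryl)-3-hydroxypropanoate | CCOC(=O)C(CO)P(=O)(OCC)OCC | intermediate
9 | ethyl 3-(TBSO)-2-(diethoxyphosphoryl)propanoate | CCOC(=O)C(CO[Si](C)(C)C(C)(C)C)P(=O)(OCC)OCC | intermediate
10 | ethyl (E)-2-[(TBSO)methyl]-3-[(2S,4R)-4-hydroxy-4-methyl-5-oxooxolan-2-yl]acrylate | C[C@@]1(O)C[C@@H](/C=C(/C(=O)OCC)CO[Si](C)(C)C(C)(C)C)OC1=O | intermediate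
11 | 2-methylfuran-3-carboxylic acid | Cc1occc1C(=O)O | starting material
12 | keto-acid from lactone opening | OC(=O)c1ccoc1CC(=O)[C@](C)(O)C[C@H](O)/C=C(/C(=O)OCC)CO[Si](C)(C)C(C)(C)C | intermediate
13 | C15 primary alcohol | OCc1ccoc1CC(=O)[C@](C)(O)C[C@H](O)/C=C(/C(=O)OCC)CO[Si](C)(C)C(C)(C)C | intermediate
14 | C15-TBDPS ether | CC(C)(C)[Si](c1ccccc1)(c1ccccc1)OCc1ccoc1CC(=O)[C@](C)(O)C[C@H](O)/C=C(/C(=O)OCC)CO[Si](C)(C)C(C)(C)C | intermediate
15 | tiglic acid | C/C=C(\C)C(=O)O | starting material
16 | C8 tiglate | CC(C)(C)[Si](c1ccccc1)(c1ccccc1)OCc1ccoc1CC(=O)[C@](C)(O)C[C@H](OC(=O)/C(C)=C/C)/C=C(/C(=O)OCC)CO[Si](C)(C)C(C)(C)C | intermediate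
17 | furanone–Z-enal | O=C/C=C(\C2=CC(=O)[C@@](C)(C[C@H](OC(=O)/C(C)=C/C)/C=C(/C(=O)OCC)CO[Si](C)(C)C(C)(C)C)O2)CO[Si](c1ccccc1)(c1ccccc1)C(C)(C)C | intermediate
18 | allylic alcohol | O=C/C=C(\C2=CC(=O)[C@@](C)(C[C@H](OC(=O)/C(C)=C/C)/C=C(/C(=O)OCC)CO)O2)CO[Si](c1ccccc1)(c1ccccc1)C(C)(C)C | intermediate
19 | allylic bromide | O=C/C=C(\C2=CC(=O)[C@@](C)(C[C@H](OC(=O)/C(C)=C/C)/C=C(/C(=O)OCC)CBr)O2)CO[Si](c1ccccc1)(c1ccccc1)C(C)(C)C | intermediate
20 | macrocycle, C15-TBDPS ether | C=C1C(=O)O[C@@H]2/C=C(/CO[Si](c3ccccc3)(c3ccccc3)C(C)(C)C)C3=CC(=O)[C@@](C)(C[C@H](OC(=O)/C(C)=C/C)[C@@H]12)O3 | intermediate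
21 | Lychnophorolide B | C=C1C(=O)O[C@@H]2/C=C(/CO)C3=CC(=O)[C@@](C)(C[C@H](OC(=O)/C(C)=C/C)[C@@H]12)O3 | target

## Step count
Total steps: 16, including the 2-step preparation of HWE reagent 9 (Steps 5–6).
Longest linear sequence: 14 steps (Steps 1–4, then 7–16).

## Three steps most likely to fail
1. **Step 15 (macrocyclic Cr allylation).** Yield and the C6/C7 diastereoselectivity relative to C8 are uncertain. Fallback: skip the allyl halide and close the ring by Pd(OAc)2/PPh3/Et3B umpolung allylation of alcohol 18, which proceeds through a π-allylpalladium/allylboron species rather than allylchromium.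
2. **Step 12 (dearomative cascade).** Possible problems are E/Z isomerisation of the enal, bromination at C5 or C2 instead of oxidation, and incomplete cyclodehydration. Fallback: build the furanone by 5-endo-dig oxa-Michael cyclisation of a tertiary α-hydroxy ynone (Et2NH or AuCl3), with the Z-enal built by Sonogashira coupling to a Z-β-iodoacrolein equivalent.
3. **Step 8 (lateral carbanion addition).** The hindered, α-quaternary lactone carbonyl (bearing an α-alkoxide) may not be attacked, and the carbanion may deprotonate the acidic C8–H or add in conjugate fashion to the enoate. Fallback: open lactone 10 with MeLi after O-silylation to give the α-silyloxy methyl ketone, then couple it with 2-bromo-3-(silyloxymethyl)furan by Pd-catalysed α-arylation to form the same C2–C3 bond.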